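**Strategy.** The furanone is carried as an aromatic 2‑methoxyfuran and built around its ring oxygen. The C2–O1–C5 array of the lactone is a mesoionic carbonyl ylide (a 2‑methoxy‑isomünchnone from a diazoacetyl carbamate), and the ring C3=C4 bond is the terminal alkyne of a triol‑bearing 1,3‑diyne. One rhodium‑catalysed operation (ylide formation, [3+2] cycloaddition, loss of methyl isocyanate) joins the future carbonyl carbon to C3 and C5 to C4. Trans‑reduction of the remaining alkyne, C5 lithiation, addition to a C22 polyenal and acid then dearomatise the furfuryl carbinol stereoconvergently to the (Z)‑γ‑alkylidenebutenolide.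

Key step: step 9

Remark 1: (4R,6R)‑4‑hydroxy‑2,2,6‑trimethylcyclohexanone (1, (−)‑actinol) is taken as a catalogue chiral‑pool ketone; it is the only source of chirality and supplies both six‑membered rings.
Remark 2: In the Why lines the cyclohexane carbinol carbons carry carotenoid locants (C3, C5, C6); furan/furanone locants are O1, C2 (alkoxy or carbonyl carbon), C3, C4, C5.

**Step 1**
Reactants: 1 (4R,6R)-4-hydroxy-2,2,6-trimethylcyclohexan-1-one
Product: 2 (4R,6R)-2,2,6-trimethyl-4-(triethylsilyloxy)cyclohexan-1-one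
Conditions: TESCl, imidazole, CH2Cl2, 0 °C → rt
Reagents that add atoms: chlorotriethylsilane, CC[Si](Cl)(CC)CC
Why: Imidazole‑promoted silyl ether formation at the only hydroxyl should proceed without touching either stereocentre.

**Step 2**
Reactants: 2 (4R,6R)-2,2,6-trimethyl-4-(triethylsilyloxy)cyclohexan-1-one
Product: 4 (4R)-2,6,6-trimethyl-4-(triethylsilyloxy)cyclohex-1-en-1-yl trifluoromethanesulfonate, via lithium enolate 3 (not isolated)
Conditions: LDA, THF, −78 °C; PhNTf2, −78 °C → rt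
Reagents that add atoms: N-phenyl-bis(trifluoromethanesulfonimide), O=S(=O)(N(c1ccccc1)S(=O)(=O)C(F)(F)F)C(F)(F)F
Why: Only one α‑carbon carries hydrogen, so a single enolate should form and be O‑sulfonylated (enol triflate formation); the methyl‑bearing stereocentre is erased on purpose.

**Step 3**
Reactants: 4 (4R)-2,6,6-trimethyl-4-(triethylsilyloxy)cyclohex-1-en-1-yl trifluoromethanesulfonate; 5 1,4-bis(trimethylsilyl)buta-1,3-diyne
Product: 8 triethyl({(1R)-3,5,5-trimethyl-4-[4-(trimethylsilyl)buta-1,3-diyn-1-yl]cyclohex-3-en-1-yl}oxy)silane, via lithium diynide 6 (not isolated), via diynylzinc chloride 7 (not isolated)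
Conditions: 5, MeLi·LiBr, THF, rt; ZnCl2, 0 °C; then 4, Pd(PPh3)4 (5 mol%), THF, rt → 45 °C
Reagents that add atoms: none
Why: Selective removal of one silyl group by methyllithium, transmetalation to zinc and Negishi alkynyl–alkenyl coupling should install the whole C4 diyne on the hindered enol triflate in one flask.

**Step 4**
Reactants: 8 triethyl({(1R)-3,5,5-trimethyl-4-[4-(trimethylsilyl)buta-1,3-diyn-1-yl]cyclohex-3-en-1-yl}oxy)silane
Product: 9 (1R)-4-(buta-1,3-diyn-1-yl)-3,5,5-trimethylcyclohex-3-en-1-ol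
Conditions: TBAF (2.5 equiv), THF, 0 °C; product kept cold in solution
Reagents that add atoms: none
Why: Fluoride‑mediated desilylation should cleave the O–Si and the C(sp)–Si bond together, freeing the hydroxyl that directs the next step and the terminal alkyne needed for the key step.

**Step 5**
Reactants: 9 (1R)-4-(buta-1,3-diyn-1-yl)-3,5,5-trimethylcyclohex-3-en-1-ol
Product: 10 (1S,3S,6S)-6-(buta-1,3-diyn-1-yl)-1,5,5-trimethyl-7-oxabicyclo[4.1.0]heptan-3-ol
Conditions: VO(acac)2 (5 mol%), t-BuOOH (1.5 equiv, decane), toluene, 0 °C → rt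
Reagents that add atoms: tert-butyl hydroperoxide, CC(C)(C)OO
Why: Hydroxyl‑directed vanadium‑catalysed epoxidation of a homoallylic cyclohexenol should deliver oxygen to the face syn to the C3 hydroxyl, so both epoxide centres are set by the existing carbinol centre, and the alkynes are inert to the metal peroxide.

**Step 6**
Reactants: 10 (1S,3S,6S)-6-(buta-1,3-diyn-1-yl)-1,5,5-trimethyl-7-oxabicyclo[4.1.0]heptan-3-ol
Product: 11 (1S,2R,4S)-1-(buta-1,3-diyn-1-yl)-2,6,6-trimethylcyclohexane-1,2,4-triol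
Conditions: HClO4 (10 mol%), THF/H2O 3:1, 0 °C → rt
Reagents that add atoms: water, O
Why: Acid‑catalysed anti hydrolysis of the epoxide should occur at the methyl‑bearing carbon C5, which is remote from the inductively deactivating alkynyl group and the shielding gem‑dimethyl group, so C5 is inverted, C6 is retained and the trans‑5,6‑diol results; the cis C3 hydroxyl cannot reach the backside, so no oxabicycle should form.

**Step 7**
Reactants: 12 methyl N-methylcarbamate; 13 bromoacetyl bromide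
Product: 15 methyl N-(2-bromoacetyl)-N-methylcarbamate, via lithiated carbamate 14 (not isolated)
Conditions: 12, LiHMDS, THF, −78 °C; then 13, −78 → 0 °C
Reagents that add atoms: none
Why: N‑Acylation of the lithium carbamate by the acid bromide should give the imide, the acyl bromide being far more electrophilic than the alkyl bromide.

**Step 8**
Reactants: 15 methyl N-(2-bromoacetyl)-N-methylcarbamate
Product: 16 methyl N-(2-diazoacetyl)-N-methylcarbamate
Conditions: TsNHNHTs, DBU, THF, 0 °C
Reagents that add atoms: N,N'-ditosylhydrazine, Cc1ccc(cc1)S(=O)(=O)NNS(=O)(=O)c1ccc(C)cc1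
Why: Alkylation of the bis‑sulfonyl hydrazide by the bromoacetyl group followed by base‑induced loss of two sulfinates (diazo synthesis from α‑bromoacetyl compounds) should give the acceptor diazo imide without a diazo‑transfer/deacylation detour.

**Step 9**
Reactants: 11 (1S,2R,4S)-1-(buta-1,3-diyn-1-yl)-2,6,6-trimethylcyclohexane-1,2,4-triol; 16 methyl N-(2-diazoacetyl)-N-methylcarbamate
Product: 19 (1S,2R,4S)-1-[(2-methoxyfuran-3-yl)ethynyl]-2,6,6-trimethylcyclohexane-1,2,4-triol, via mesoionic isomünchnone 17 (not isolated), via oxa-bridged cycloadduct 18 (not isolated)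
Conditions: Rh2(OAc)4 (2 mol%), CH2Cl2, 35 °C, 16 (2 equiv) added over 4 h, N2 sweep
Reagents that add atoms: none
Why: Rh2(OAc)4 should convert 16 into a carbenoid that is captured intramolecularly by the carbamate carbonyl oxygen to give the mesoionic carbonyl ylide 17, whose C2–O1–C5 triad is the lactone C–O–C unit of the target. The dipole should add across the terminal alkyne of 11 in a concerted, asynchronous [3+2] cycloaddition (closest known type: isomünchnone–alkyne cycloaddition with cycloreversion, the mesoionic counterpart of the oxazole Diels–Alder/retro‑Diels–Alder furan synthesis), and the bridged adduct 18 should lose methyl isocyanate by retro‑[4+2], aromatisation to the furan driving the sequence. The furan ring is thus closed by an intermolecular (3+2) annulation in which both new bonds are C–C bonds, C2 to the internal alkyne carbon and C5 to the terminal CH. No lasting stereocentre is created: the two bridgeheads of 18 vanish on cycloreversion and the three carbinol centres of 11 are untouched. The step needs regioselectivity, which should follow from attack of the enolate‑like C5 of the dipole on the electrophilic terminal carbon of the conjugated diyne while the oxocarbenium‑like C2 closes on the internal carbon, and site selectivity, since the second triple bond is buried between the tertiary carbinol and the gem‑dimethyl group. Chemoselectivity over O–H insertion rests on the much faster five‑membered ylide closure and on slow addition of 16, the tertiary hydroxyls being hindered and the secondary one dilute.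

**Step 10**
Reactants: 19 (1S,2R,4S)-1-[(2-methoxyfuran-3-yl)ethynyl]-2,6,6-trimethylcyclohexane-1,2,4-triol
Product: 20 (1R,2R,4S)-1-[(E)-2-(2-methoxyfuran-3-yl)ethenyl]-2,6,6-trimethylcyclohexane-1,2,4-triol
Conditions: Red-Al (6 equiv), THF, 0 °C → rt; aq. Rochelle salt
Reagents that add atoms: none
Why: Alkoxide‑directed trans‑hydroalumination of the propargylic alcohol followed by protonolysis should give the E‑alkene only, and the aromatic methoxyfuran is inert to hydride, which is why the reduction is placed after the cycloaddition.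

**Step 11**
Reactants: 4 (4R)-2,6,6-trimethyl-4-(triethylsilyloxy)cyclohex-1-en-1-yl trifluoromethanesulfonate; 21 (E)-3-methylpent-2-en-4-yn-1-ol
Product: 22 (2E)-3-methyl-5-[(4R)-2,6,6-trimethyl-4-(triethylsilyloxy)cyclohex-1-en-1-yl]pent-2-en-4-yn-1-ol
Conditions: Pd(PPh3)4 (5 mol%), CuI (10 mol%), i-Pr2NH, DMF, rt
Reagents that add atoms: none
Why: Sonogashira coupling of the enol triflate with the terminal enynol should give the acetylenic C15 unit with the E‑geometry of the building block retained.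

**Step 12**
Reactants: 22 (2E)-3-methyl-5-[(4R)-2,6,6-trimethyl-4-(triethylsilyloxy)cyclohex-1-en-1-yl]pent-2-en-4-yn-1-ol
Product: 23 (2E)-3-methyl-5-[(4R)-2,6,6-trimethyl-4-(triethylsilyloxy)cyclohex-1-en-1-yl]pent-2-en-4-ynal
Conditions: MnO2, CH2Cl2, rt
Reagents that add atoms: none
Why: Manganese dioxide oxidation is selective for the allylic primary alcohol and should leave the silyl ether and the enyne untouched.

**Step 13**
Reactants: 23 (2E)-3-methyl-5-[(4R)-2,6,6-trimethyl-4-(triethylsilyloxy)cyclohex-1-en-1-yl]pent-2-en-4-ynal; 24 triethyl 4-phosphonocrotonate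
Product: 26 ethyl (2E,4E,6E)-7-methyl-9-[(4R)-2,6,6-trimethyl-4-(triethylsilyloxy)cyclohex-1-en-1-yl]nona-2,4,6-trien-8-ynoate, via phosphonate carbanion 25 (not isolated)
Conditions: 24, LiHMDS, THF, −78 °C; then 23, −78 → 0 °C
Reagents that add atoms: none
Why: The vinylogous Horner–Wadsworth–Emmons olefination should add four carbons and form the new disubstituted double bond with E selectivity.

**Step 14**
Reactants: 26 ethyl (2E,4E,6E)-7-methyl-9-[(4R)-2,6,6-trimethyl-4-(triethylsilyloxy)cyclohex-1-en-1-yl]nona-2,4,6-trien-8-ynoate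
Product: 27 (2E,4E,6E)-7-methyl-9-[(4R)-2,6,6-trimethyl-4-(triethylsilyloxy)cyclohex-1-en-1-yl]nona-2,4,6-trien-8-yn-1-ol
Conditions: DIBAL-H (2.5 equiv), CH2Cl2, −78 °C; aq. Rochelle salt
Reagents that add atoms: none
Why: DIBAL reduction of the conjugated ester should stop cleanly at the allylic alcohol (1,2‑reduction) without touching alkyne or silyl ether.

**Step 15**
Reactants: 27 (2E,4E,6E)-7-methyl-9-[(4R)-2,6,6-trimethyl-4-(triethylsilyloxy)cyclohex-1-en-1-yl]nona-2,4,6-trien-8-yn-1-ol
Product: 28 (2E,4E,6E)-7-methyl-9-[(4R)-2,6,6-trimethyl-4-(triethylsilyloxy)cyclohex-1-en-1-yl]nona-2,4,6-trien-8-ynal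
Conditions: MnO2, CH2Cl2, rt, dark
Reagents that add atoms: none
Why: Allylic oxidation with manganese dioxide should give the trienynal without over‑oxidation.

**Step 16**
Reactants: 28 (2E,4E,6E)-7-methyl-9-[(4R)-2,6,6-trimethyl-4-(triethylsilyloxy)cyclohex-1-en-1-yl]nona-2,4,6-trien-8-ynal; 29 2-(triphenyl-λ5-phosphanylidene)propanal
Product: 30 (2E,4E,6E,8E)-2,9-dimethyl-11-[(4R)-2,6,6-trimethyl-4-(triethylsilyloxy)cyclohex-1-en-1-yl]undeca-2,4,6,8-tetraen-10-ynal
Conditions: toluene, 80 °C, dark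
Reagents that add atoms: none
Why: The Wittig reaction of the stabilised formyl ylide should install the α‑methyl enal terminus with E selectivity and give the aldehyde directly.

**Step 17**
Reactants: 20 (1R,2R,4S)-1-[(E)-2-(2-methoxyfuran-3-yl)ethenyl]-2,6,6-trimethylcyclohexane-1,2,4-triol; 30 (2E,4E,6E,8E)-2,9-dimethyl-11-[(4R)-2,6,6-trimethyl-4-(triethylsilyloxy)cyclohex-1-en-1-yl]undeca-2,4,6,8-tetraen-10-ynal
Product: 33 (5Z)-3-[(E)-2-[(1R,2R,4S)-1,2,4-trihydroxy-2,6,6-trimethylcyclohexyl]ethenyl]-5-[(2E,4E,6E,8E)-11-[(4R)-4-hydroxy-2,6,6-trimethylcyclohex-1-en-1-yl]-2,9-dimethylundeca-2,4,6,8-tetraen-10-yn-1-ylidene]furan-2(5H)-one, via C5-lithiofuran 31 (not isolated), via furfuryl carbinol 32 (not isolated)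
Conditions: n-BuLi (4.1 equiv), THF, −78 → −20 °C; 30, −78 °C; then 1 M aq. HCl/THF, 0 °C → rt
Reagents that add atoms: water, O
Why: After the three hydroxyls are converted into lithium alkoxides the furan should be lithiated at C5 (α‑metalation of a 2‑alkoxyfuran) and add 1,2 to the non‑enolisable enal; on acidification the furfuryl carbinol should ionise, water add to the methoxy‑oxocarbenium carbon and methanol leave (dehydrative unmasking of a 5‑(1‑hydroxyalkyl)‑2‑alkoxyfuran to a γ‑alkylidenebutenolide), both carbinol epimers converging through the delocalised cation on the thermodynamically favoured Z exocyclic olefin, while the same acid cleaves the triethylsilyl ether.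

**Compound list**
1 | (4R,6R)-4-hydroxy-2,2,6-trimethylcyclohexan-1-one ((−)-actinol) | O=C1C(C)(C)C[C@H](O)C[C@H]1C | starting material
2 | (4R,6R)-2,2,6-trimethyl-4-(triethylsilyloxy)cyclohexan-1-one | O=C1C(C)(C)C[C@H](O[Si](CC)(CC)CC)C[C@H]1C | intermediate
3 | lithium (4R)-2,6,6-trimethyl-4-(triethylsilyloxy)cyclohex-1-en-1-olate (not isolated) | CC1=C(O[Li])C(C)(C)C[C@H](O[Si](CC)(CC)CC)C1 | intermediate
4 | (4R)-2,6,6-trimethyl-4-(triethylsilyloxy)cyclohex-1-en-1-yl trifluoromethanesulfonate | CC1=C(OS(=O)(=O)C(F)(F)F)C(C)(C)C[C@H](O[Si](CC)(CC)CC)C1 | intermediate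
5 | 1,4-bis(trimethylsilyl)buta-1,3-diyne | C[Si](C)(C)C#CC#C[Si](C)(C)C | starting material
6 | lithium 4-(trimethylsilyl)buta-1,3-diyn-1-ide (not isolated) | [Li]C#CC#C[Si](C)(C)C | intermediate
7 | chloro[4-(trimethylsilyl)buta-1,3-diyn-1-yl]zinc (not isolated) | Cl[Zn]C#CC#C[Si](C)(C)C | intermediate
8 | triethyl({(1R)-3,5,5-trimethyl-4-[4-(trimethylsilyl)buta-1,3-diyn-1-yl]cyclohex-3-en-1-yl}oxy)silane | CC1=C(C#CC#C[Si](C)(C)C)C(C)(C)C[C@H](O[Si](CC)(CC)CC)C1 | intermediate
9 | (1R)-4-(buta-1,3-diyn-1-yl)-3,5,5-trimethylcyclohex-3-en-1-ol | CC1=C(C#CC#C)C(C)(C)C[C@H](O)C1 | intermediate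
10 | (1S,3S,6S)-6-(buta-1,3-diyn-1-yl)-1,5,5-trimethyl-7-oxabicyclo[4.1.0]heptan-3-ol (epoxide oxygen cis to the hydroxyl) | C#CC#C[C@]12O[C@@]1(C)C[C@@H](O)CC2(C)C | intermediate
11 | (1S,2R,4S)-1-(buta-1,3-diyn-1-yl)-2,6,6-trimethylcyclohexane-1,2,4-triol (1-OH/2-OH trans, 1-OH/4-OH cis) | C#CC#C[C@@]1(O)C(C)(C)C[C@H](O)C[C@@]1(C)O | intermediate
12 | methyl N-methylcarbamate | CNC(=O)OC | starting material
13 | bromoacetyl bromide | BrCC(Br)=O | starting material
14 | N-lithio derivative of methyl N-methylcarbamate (not isolated) | [Li]N(C)C(=O)OC | intermediate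
15 | methyl N-(2-bromoacetyl)-N-methylcarbamate | COC(=O)N(C)C(=O)CBr | intermediate
16 | methyl N-(2-diazoacetyl)-N-methylcarbamate | COC(=O)N(C)C(=O)C=[N+]=[N-] | intermediate
17 | 2-methoxy-3-methyl-1,3-oxazol-3-ium-4-olate (isomünchnone, not isolated) | COC1=[O+]C=C([O-])N1C | intermediate
18 | 1-methoxy-2-methyl-6-{[(1S,2R,4S)-1,2,4-trihydroxy-2,6,6-trimethylcyclohexyl]ethynyl}-7-oxa-2-azabicyclo[2.2.1]hept-5-en-3-one (bridgeheads as formed, not isolated) | COC12OC(C(=O)N2C)C=C1C#C[C@@]1(O)C(C)(C)C[C@H](O)C[C@@]1(C)O | intermediate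
19 | (1S,2R,4S)-1-[(2-methoxyfuran-3-yl)ethynyl]-2,6,6-trimethylcyclohexane-1,2,4-triol | COc1occc1C#C[C@@]1(O)C(C)(C)C[C@H](O)C[C@@]1(C)O | intermediate
20 | (1R,2R,4S)-1-[(E)-2-(2-methoxyfuran-3-yl)ethenyl]-2,6,6-trimethylcyclohexane-1,2,4-triol | COc1occc1/C=C/[C@@]1(O)C(C)(C)C[C@H](O)C[C@@]1(C)O | intermediate
21 | (E)-3-methylpent-2-en-4-yn-1-ol | C#C/C(C)=C/CO | starting material
22 | (2E)-3-methyl-5-[(4R)-2,6,6-trimethyl-4-(triethylsilyloxy)cyclohex-1-en-1-yl]pent-2-en-4-yn-1-ol | CC1=C(C#C/C(C)=C/CO)C(C)(C)C[C@H](O[Si](CC)(CC)CC)C1 | intermediate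
23 | (2E)-3-methyl-5-[(4R)-2,6,6-trimethyl-4-(triethylsilyloxy)cyclohex-1-en-1-yl]pent-2-en-4-ynal | CC1=C(C#C/C(C)=C/C=O)C(C)(C)C[C@H](O[Si](CC)(CC)CC)C1 | intermediate
24 | triethyl 4-phosphonocrotonate (ethyl (2E)-4-(diethoxyphosphoryl)but-2-enoate) | CCOC(=O)/C=C/CP(=O)(OCC)OCC | starting material
25 | lithium salt of the C4 carbanion of 24 (not isolated) | [Li+].CCOC(=O)/C=C/[CH-]P(=O)(OCC)OCC | intermediate
26 | ethyl (2E,4E,6E)-7-methyl-9-[(4R)-2,6,6-trimethyl-4-(triethylsilyloxy)cyclohex-1-en-1-yl]nona-2,4,6-trien-8-ynoate | CC1=C(C#C/C(C)=C/C=C/C=C/C(=O)OCC)C(C)(C)C[C@H](O[Si](CC)(CC)CC)C1 | intermediate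
27 | (2E,4E,6E)-7-methyl-9-[(4R)-2,6,6-trimethyl-4-(triethylsilyloxy)cyclohex-1-en-1-yl]nona-2,4,6-trien-8-yn-1-ol | CC1=C(C#C/C(C)=C/C=C/C=C/CO)C(C)(C)C[C@H](O[Si](CC)(CC)CC)C1 | intermediate
28 | (2E,4E,6E)-7-methyl-9-[(4R)-2,6,6-trimethyl-4-(triethylsilyloxy)cyclohex-1-en-1-yl]nona-2,4,6-trien-8-ynal | CC1=C(C#C/C(C)=C/C=C/C=C/C=O)C(C)(C)C[C@H](O[Si](CC)(CC)CC)C1 | intermediate
29 | 2-(triphenyl-λ5-phosphanylidene)propanal | CC(C=O)=P(c1ccccc1)(c1ccccc1)c1ccccc1 | starting material
30 | (2E,4E,6E,8E)-2,9-dimethyl-11-[(4R)-2,6,6-trimethyl-4-(triethylsilyloxy)cyclohex-1-en-1-yl]undeca-2,4,6,8-tetraen-10-ynal | CC1=C(C#C/C(C)=C/C=C/C=C/C=C(C)/C=O)C(C)(C)C[C@H](O[Si](CC)(CC)CC)C1 | intermediate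
31 | C5-lithiated trilithium trialkoxide of 20 (not isolated) | COc1oc([Li])cc1/C=C/[C@@]1(O[Li])C(C)(C)C[C@H](O[Li])C[C@@]1(C)O[Li] | intermediate
32 | furfuryl carbinol from 31 and 30, neutral form, both epimers at the new carbinol carbon (not isolated) | COc1oc(C(O)/C(C)=C/C=C/C=C/C=C(C)/C#CC2=C(C)C[C@@H](O[Si](CC)(CC)CC)CC2(C)C)cc1/C=C/[C@@]1(O)C(C)(C)C[C@H](O)C[C@@]1(C)O | intermediate
33 | (5Z)-3-[(E)-2-[(1R,2R,4S)-1,2,4-trihydroxy-2,6,6-trimethylcyclohexyl]ethenyl]-5-[(2E,4E,6E,8E)-11-[(4R)-4-hydroxy-2,6,6-trimethylcyclohex-1-en-1-yl]-2,9-dimethylundeca-2,4,6,8-tetraen-10-yn-1-ylidene]furan-2(5H)-one | CC1=C(C#C/C(C)=C/C=C/C=C/C=C(C)/C=C2C=C(/C=C/[C@@]3(O)C(C)(C)C[C@H](O)C[C@@]3(C)O)C(=O)O/2)C(C)(C)C[C@H](O)C1 | target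

**Step count.** Total: 17 steps. Longest linear sequence: 9 steps (1–6, 9, 10, 17; the polyenal branch 1, 2, 11–16, 17 is equally long).

**Steps most likely to fail**

Step 9 (key step). The dipole may be protonated or trapped by the free hydroxyls, the carbenoid may be diverted to O–H insertion, or the dipole may add to the diyne with the opposite orientation. Fallback, setting out from 11 and returning at 19: the same two bonds are made without a carbenoid by the thermal oxazole–alkyne Diels–Alder/retro‑Diels–Alder furan synthesis. 5‑Methoxy‑4‑methyloxazole F1 (from methyl N‑formylalaninate by P2O5 cyclodehydration) is heated with 11 in toluene at 110–120 °C. Addition across C2/C5 of the azadiene, with the alkoxy‑bearing carbon bonding to the substituted alkyne carbon, should give the 7‑oxa‑2‑azabicyclo[2.2.1]heptadiene adduct F2, which extrudes acetonitrile to give 19.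

Step 17. Metalation may be unselective in the presence of three alkoxides (incomplete C5 lithiation, carbolithiation of the alkoxide‑flanked vinylfuran). In the acid phase the hemi‑orthoester may open to the 4‑oxo ester instead of closing to the lactone, or the polyene may lose geometric integrity. Fallback, setting out from 20 and returning at 33, uses a silyloxyfuran instead of a lithiofuran and separates C–C bond formation from elimination:
- Dilute aqueous acid converts 20 into 3‑[(E)‑2‑[(1R,2R,4S)‑1,2,4‑trihydroxy‑2,6,6‑trimethylcyclohexyl]ethenyl]furan‑2(5H)‑one F3.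
- TESOTf/Et3N gives the per‑silylated 2‑(triethylsilyloxy)furan F4.
- BF3·OEt2‑mediated vinylogous Mukaiyama aldol addition to 30 at −78 °C gives the γ‑(1‑hydroxyalkyl)butenolide F5 as a diastereomer mixture.
- Mitsunobu‑type anti‑elimination (DEAD/PPh3) gives the tetrakis‑triethylsilyl ether of the target F6.
- HF·pyridine removes the silyl groups to give 33.

Step 5. Oxygen transfer to the conjugation‑deactivated tetrasubstituted alkene may be slow, and facial selectivity may erode if delivery is not fully hydroxyl‑bound.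

**Further compounds**
F1 | step 9 | 5-methoxy-4-methyl-1,3-oxazole | COc1ocnc1C
F2 | step 9 | 1-methoxy-3-methyl-6-{[(1S,2R,4S)-1,2,4-trihydroxy-2,6,6-trimethylcyclohexyl]ethynyl}-7-oxa-2-azabicyclo[2.2.1]hepta-2,5-diene (not isolated) | COC12OC(N=C1C)C=C2C#C[C@@]1(O)C(C)(C)C[C@H](O)C[C@@]1(C)O
F3 | step 17 | 3-[(E)-2-[(1R,2R,4S)-1,2,4-trihydroxy-2,6,6-trimethylcyclohexyl]ethenyl]furan-2(5H)-one | O=C1OCC=C1/C=C/[C@@]1(O)C(C)(C)C[C@H](O)C[C@@]1(C)O
F4 | step 17 | 2-(triethylsilyloxy)-3-[(E)-2-(tris-O-triethylsilyl triol ring)ethenyl]furan | CC[Si](CC)(CC)Oc1occc1/C=C/[C@@]1(O[Si](CC)(CC)CC)C(C)(C)C[C@H](O[Si](CC)(CC)CC)C[C@@]1(C)O[Si](CC)(CC)CC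
F5 | step 17 | γ-(1-hydroxyalkyl)butenolide aldol adduct of F4 and 30 (diastereomer mixture at C5 and the carbinol carbon) | O=C1OC(C(O)/C(C)=C/C=C/C=C/C=C(C)/C#CC2=C(C)C[C@@H](O[Si](CC)(CC)CC)CC2(C)C)C=C1/C=C/[C@@]1(O[Si](CC)(CC)CC)C(C)(C)C[C@H](O[Si](CC)(CC)CC)C[C@@]1(C)O[Si](CC)(CC)CC
F6 | step 17 | tetrakis-O-triethylsilyl ether of 33 | CC1=C(C#C/C(C)=C/C=C/C=C/C=C(C)/C=C2C=C(/C=C/[C@@]3(O[Si](CC)(CC)CC)C(C)(C)C[C@H](O[Si](CC)(CC)CC)C[C@@]3(C)O[Si](CC)(CC)CC)C(=O)O/2)C(C)(C)C[C@H](O[Si](CC)(CC)CC)C1
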